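Abbreviations used throughout: Bn = benzyl, TBS = tert-butyldimethylsilyl, TIPS = triisopropylsilyl; ArB = 3-(benzyloxy)-2,4-dimethoxyphenyl (ring B of the isoflavan); ArP = 4-(allyloxy)-2,6-bis(benzyloxy)phenyl (the phloroglucinol-derived ring that becomes ring A of the flavanone); Chr = (3R,4S)-7-(benzyloxy)-3-ArB-chroman-4-yl. Locants C2, C3, C4 and C4a–C8a without further qualification are those of the isoflavan.

## The problem

Target 36 is (2S)-naringenin bearing a (3R,4S)-isoflavan-4-yl group at C6 of its phloroglucinol ring. The two heterocycles meet in a single C–C bond at a crowded, doubly benzylic methine (C4) that also neighbours the C3 aryl group. C3 and C4 are adjacent and trans, so they can be set together in one bond-forming event. Flavanone C2 lies five bonds from C4, gets no useful bias from it and needs reagent control. The flavanone must be the 6- and not the 8-substituted isomer, so of the three phloroglucinol oxygens exactly the one para to the isoflavanyl carbon has to become the pyranone oxygen. The C4–aryl bond is acid-labile, because ipso-protonation of the phloroglucinol ring releases a C4 cation stabilised by O1 and the 7-oxygen. The flavanone loses its C2 configuration and its 6/8 regiochemistry by base-induced opening to the chalcone, and five phenols must be freed at the end without either event. The feature that opens the chosen route is ring A of the isoflavan (C4a–C8a): a resorcinol in which C4a carries the C4 chain, C8a carries the ring oxygen ortho to it, C7 carries a hydroxyl para to it, and C5, C6 and C8 bear hydrogen. This is the substitution pattern produced when a 2-substituted vinylketene combines with a siloxyethyne, so ring A can be built last onto an open chain that already holds C2, C3 and C4.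

## Retrosynthesis

**36 ⇒ 35.** Five O–benzyl bonds are cut. Benzyl is the only group that can leave from all five phenols under neutral conditions, which the acid-labile C4–aryl bond and the base-labile flavanone both demand. The forward step is a hydrogenolysis that must stop before the aryl ketone or the benzylic C2–O1 bond is reduced.

**35 ⇒ 33 + 34.** The flavanone C2–aryl bond is cut, giving chromone 33 and 4-(benzyloxy)phenylboronic acid 34. The neighbouring cut, O1–C2 (closure of a 2'-hydroxychalcone), is reversible and poorly controlled for a plain chalcone. The cut at C4–C4a needs acid. Aryl transfer to a chromone is irreversible, and its facial sense is set by the ligand, which is what a stereocentre remote from C3/C4 requires.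

**33 ⇒ 31 ⇒ 30 ⇒ 29.** The three-carbon unit C4–C3–C2 of the pyranone is removed: ynone cyclisation (O1–C2), ethynyl addition (C3–C4) and ortho-formylation (C4–C4a) lead back to phenol 29. Against a Friedel–Crafts acetylation this has three advantages:
- it uses no acid;
- it cannot attack the equally electron-rich isoflavan ring A or ring B, because only the free phenol ring is formylated;
- it places the carbonyl next to the one oxygen that was kept distinct, which settles the 6- versus 8-isomer question.

The forward steps need a single free phenol, hence 29 ⇒ 28 by removal of an allyl group that is orthogonal to benzyl.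

**28 ⇒ 27 ⇒ 26 ⇒ 25.** The pyran O1–C2 bond is cut (Mitsunobu closure of phenol-alcohol 27). Both hydroxyls of 27 are released together from silyl ethers, after the C7 phenol of 25 has been benzylated. The two ring-A oxygens of 25 are already differentiated (free C7–OH, C8a–OTIPS), so no selectivity problem arises.

**25 ⇒ 19 + 20 (key disconnection).** Ring A is dismantled completely: C4a–C5, C4a–C8a, C7–C8 and C6–C7 are cut, giving α-diazo vinyl ketone 19 and (triisopropylsilyloxy)ethyne 20. Compared with attaching a finished resorcinol to C4 (a Friedel–Crafts bond that forms under acid and is reversible), this removes an entire arene and leaves an acyclic chain. In that chain C3 and C4 are ordinary sp3 centres β and γ to a ketone. The forward reaction must deliver the vinyl shift, the regiochemistry of the ketene–ynol ether cycloaddition and the electrocyclic cascade without touching C3/C4.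

**19 ⇒ 17 ⇒ 16 ⇒ 15 ⇒ 14.** The diazo group comes from diazo transfer to the only enolisable position of vinyl ketone 17. The vinyl group comes from Weinreb amide 16, and the amide and the silyl ether come from δ-lactone 14. The lactone stores both chain ends (acyl carbon and C2 oxygen) in one stable, non-epimerisable ring.

**14 ⇒ 13 ⇒ 5 + 10.** The C3–C4 bond is cut between the α-carbon of arylacetaldehyde 5 and the β-carbon of alkylidene malonate 10. This makes both stereocentres in one catalytic step and maps every carbon: the malonate becomes C4a and its carbonyl, and the aldehyde becomes C2. A nitroalkene acceptor would be more reactive but carries the wrong atoms. The forward reaction must be syn-selective and must cope with a hindered, electron-rich acceptor.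

**10 ⇒ 8 + 9; 8 ⇒ 7 ⇒ 6; 5 ⇒ 3 ⇒ 2 ⇒ 1.** Knoevenagel condensation, O-allylation and a para-selective formylation lead to 3,5-bis(benzyloxy)phenol 6. This installs the allyl/benzyl differentiation of the para-oxygen at the outset, where the ring is still symmetric. Aldehyde 5 comes from 2,6-dimethoxyphenol 1 by benzylation, formylation and one-carbon homologation.

## Roads not taken

Alternative 1: The cut is the C4a–C5 bond of the flavanone phloroglucinol ring. That ring is unravelled into a β,δ-diketo ester chain hanging from a preformed (2S)-2-aryl-2,3-dihydropyran-4-one, A1. In the forward sense Mg(OMe)2 would enolise the side chain, C4a would attack the methyl ester, and the new carbocycle would aromatise to A2, the target with only three benzyl ethers left.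
- Merits: the 5- and 7-hydroxyls arise free. The isoflavanyl carbon is locked between the two carbonyls, so the 6/8 question and the need to single out one phloroglucinol oxygen disappear. C2 can be set on a small ring.
- Weak points: the most acidic hydrogen of A1 sits on the methine between ketone and ester that also bears the bulky isoflavanyl group. The base would therefore first form a chelated enolate that deactivates the very ester to be attacked. The dihydropyranone is a β-alkoxy ketone that base can open by β-elimination, which would racemise C2. The chain can also close through oxygen. Assembling A1 requires joining the isoflavan C4 to a tricarbonyl chain, and the key step does nothing for C3, C4 or that bond.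
- Comparison: this end game is shorter and intrinsically cleaner in regiochemistry than the chosen plan, which pays with an allyl/benzyl differentiation (steps 5 and 17) and a four-step pyranone construction (steps 18–21). Against this the chosen plan exposes no base-labile β-aryloxy ketone to enolate chemistry, creates C2 last by a ligand-controlled C–C bond formation, and uses its key step to build the isoflavan around an already defined C3–C4 pair.

Alternative 2: The cut is O1–C2 of the flavanone. A single free phenol next to an alkylidene β-keto ester, A3, would add 6-endo-trig to the double bond under a cinchona-derived bifunctional thiourea (whichever pseudoenantiomer leads to the 2S series) and give A4, whose tert-butyl ester is then removed.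
- Merits: the catalysis type is established for flavanones and is metal-free. The ester activates the acceptor, and the B-ring aldehyde enters late by Knoevenagel condensation.
- Weak points: A4 must lose its ester group under acid and heat, which are the conditions under which the C4–aryl bond cleaves and oxa-Michael adducts revert. The C2 configuration is therefore only as stable as that step allows. The β-keto ester has to be built on a hindered, electron-rich aryl ketone. The same single free phenol is required, so the protecting-group differentiation is not avoided. The key step leaves the isoflavan half and its two stereocentres to other chemistry.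
- Comparison: counted from phenol 29 this road is about as long as steps 18–21 and needs no noble metal, so in cost it is at least equal. The chosen plan sets against it an irreversible aryl transfer for C2 in a nearly neutral medium and the absence of any acid-mediated decarboxylation.

Alternative 3: The cut is C4–C4a of the flavanone. C2 is set beforehand by Mitsunobu inversion of an enantioenriched benzylic alcohol with the free phenol, giving β-aryloxy acid A5. Trifluoroacetic anhydride then forms a mixed anhydride that acylates the phloroglucinol ring ortho to the ether oxygen and closes the pyranone to A6.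
- Merits: C2 derives from a reliable asymmetric ketone reduction. The two ortho positions are equivalent, so the acylation is regiospecific. Only two operations lead from the phenol to the flavanone, clearly fewer than steps 18–21.
- Weak points: a secondary benzylic carbinol with a para-oxygenated aryl group tends to ionise or eliminate under Mitsunobu activation, which erodes the configuration. A5 can lose the phenol by β-elimination once the acid is activated. The anhydride generates CF3CO2H in the presence of the acid-labile C4–aryl bond. The 4'-acetate needs a separate basic cleavage after the epimerisable flavanone exists.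
- Comparison: in step economy this road is better. The chosen plan sets against it neutral or basic conditions throughout the late stage and no substitution step with carbocation character at C2.

Key step: step 13

Assumption: (triisopropylsilyloxy)ethyne 20 is not a common stock item; it is treated as an available reagent, drawn from a batch made by O-silylation of lithium ethynolate with triisopropylsilyl triflate. All other starting materials, the prolinol catalyst and the pyridine-oxazoline ligand are catalogue chemicals.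

## Route

Step 1
Reactants: 1 2,6-dimethoxyphenol
Product: 2 2-(benzyloxy)-1,3-dimethoxybenzene
Conditions: BnBr, K2CO3, DMF, 60 °C
Reagents that add atoms: benzyl bromide, BrCc1ccccc1
Why: Williamson etherification of the hindered phenoxide; benzyl lets this oxygen be unveiled in the final hydrogenolysis together with the other phenols.

Step 2
Reactants: 2 2-(benzyloxy)-1,3-dimethoxybenzene
Product: 3 3-(benzyloxy)-2,4-dimethoxybenzaldehyde
Conditions: POCl3, DMF, 80 °C; aq. NaOAc
Reagents that add atoms: N,N-dimethylformamide, CN(C)C=O; water, O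
Why: Vilsmeier–Haack formylation; a 1,2,3-trialkoxybenzene is attacked ortho to one methoxy group and para to the other, and the two such positions are equivalent.

Step 3
Reactants: 3 3-(benzyloxy)-2,4-dimethoxybenzaldehyde
Product: 5 2-[3-(benzyloxy)-2,4-dimethoxyphenyl]acetaldehyde, via methyl enol ether 4 (not isolated)
Conditions: Ph3P(CH2OMe)Cl, KOtBu, THF, 0 °C; then 2 M HCl, THF, rt
Reagents that add atoms: (methoxymethyl)triphenylphosphonium chloride, COC[P+](c1ccccc1)(c1ccccc1)c1ccccc1.[Cl-]; water, O
Why: Wittig one-carbon homologation to the enol ether followed by mild acid hydrolysis; the sensitive arylacetaldehyde is used at once in step 7.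

Step 4
Reactants: 6 3,5-bis(benzyloxy)phenol
Product: 7 2,6-bis(benzyloxy)-4-hydroxybenzaldehyde
Conditions: POCl3, DMF, MeCN, 0 °C → rt; H2O
Reagents that add atoms: N,N-dimethylformamide, CN(C)C=O; water, O
Why: Vilsmeier–Haack formylation of a 3,5-dialkoxyphenol goes mainly para to the free hydroxyl, as in the dimethyl ether series; the ortho isomer is removed by crystallisation or chromatography, and the free para-hydroxyl is the handle that later singles out the flavanone ring oxygen.

Step 5
Reactants: 7 2,6-bis(benzyloxy)-4-hydroxybenzaldehyde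
Product: 8 4-(allyloxy)-2,6-bis(benzyloxy)benzaldehyde
Conditions: allyl bromide, K2CO3, DMF, rt
Reagents that add atoms: allyl bromide, C=CCBr
Why: Williamson etherification of the only phenol; allyl withstands every step up to step 16 and is later removed by zerovalent palladium without acid and without touching benzyl ethers.

Step 6
Reactants: 8 4-(allyloxy)-2,6-bis(benzyloxy)benzaldehyde; 9 dimethyl malonate
Product: 10 dimethyl 2-[4-(allyloxy)-2,6-bis(benzyloxy)benzylidene]malonate
Conditions: piperidine (cat.), AcOH (cat.), toluene, reflux (Dean–Stark)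
Reagents that add atoms: none
Why: Knoevenagel condensation driven by azeotropic removal of water; with two identical ester groups there is no alkene geometry to control.

Step 7
Reactants: 5 2-[3-(benzyloxy)-2,4-dimethoxyphenyl]acetaldehyde; 10 dimethyl 2-[4-(allyloxy)-2,6-bis(benzyloxy)benzylidene]malonate
Product: 13 methyl (4S,5R)-4-ArP-5-ArB-2-oxotetrahydro-2H-pyran-3-carboxylate (C3 epimers), via Michael aldehyde 11 (not isolated), via hydroxy diester 12 (not isolated)
Conditions: (R)-α,α-diphenylprolinol TMS ether (20 mol %), PhCO2H (20 mol %), toluene, rt; then NaBH4, MeOH, 0 °C; cat. TsOH, CH2Cl2, rt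
Reagents that add atoms: none
Why: Enamine-catalysed Michael addition of an aldehyde to an alkylidene malonate: the (E)-enamine of 5, shielded on one face by the diphenyl(silyloxy)methyl group of the (R)-catalyst, attacks 10 through the usual acyclic synclinal transition state and should give the syn adduct 11 (R at the ArB carbon, S at the ArP carbon), which is the future trans-(3R,4S) pair. Immediate borohydride reduction freezes the epimerisable α-aryl aldehyde centre and the δ-hydroxy malonate lactonises; the C3 ester centre is removed in step 8 and does not matter.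

Step 8
Reactants: 13 methyl (4S,5R)-4-ArP-5-ArB-2-oxotetrahydro-2H-pyran-3-carboxylate
Product: 14 (4R,5R)-4-ArP-5-ArB-tetrahydro-2H-pyran-2-one
Conditions: LiCl, H2O, DMSO, 140 °C
Reagents that add atoms: none
Why: Krapcho dealkoxycarbonylation (chloride demethylation, then loss of CO2); neither stereocentre is α to a carbonyl, so both are untouched (the C4 descriptor changes only through CIP priorities), and the aryl allyl ether stays below its Claisen rearrangement range for the short reaction time.

Step 9
Reactants: 14 (4R,5R)-4-ArP-5-ArB-tetrahydro-2H-pyran-2-one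
Product: 15 (3R,4R)-3-ArP-4-ArB-5-hydroxy-N-methoxy-N-methylpentanamide
Conditions: MeNH(OMe)·HCl, AlMe3, CH2Cl2, 0 °C → rt
Reagents that add atoms: N,O-dimethylhydroxylamine hydrochloride, CNOC.Cl
Why: Aluminium amide aminolysis of a lactone to the Weinreb amide, which prepares the acyl carbon for a single vinyl addition and releases the primary alcohol that becomes C2.

Step 10
Reactants: 15 (3R,4R)-3-ArP-4-ArB-5-hydroxy-N-methoxy-N-methylpentanamide
Product: 16 (3R,4R)-3-ArP-4-ArB-5-[(tert-butyldimethylsilyl)oxy]-N-methoxy-N-methylpentanamide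
Conditions: TBSCl, imidazole, DMF, rt
Reagents that add atoms: tert-butyldimethylsilyl chloride, CC(C)(C)[Si](C)(C)Cl
Why: Silylation of the primary alcohol, done at once to forestall relactonisation; the TBS ether withstands Grignard reagent, amide base, light and heat and leaves together with the aryl TIPS ether in step 15.

Step 11
Reactants: 16 (3R,4R)-3-ArP-4-ArB-5-[(tert-butyldimethylsilyl)oxy]-N-methoxy-N-methylpentanamide
Product: 17 (5R,6R)-5-ArP-6-ArB-7-[(tert-butyldimethylsilyl)oxy]hept-1-en-3-one
Conditions: CH2=CHMgBr, THF, −78 → 0 °C; inverse quench into cold 1 M HCl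
Reagents that add atoms: vinylmagnesium bromide, C=C[Mg]Br
Why: Weinreb ketone synthesis; the chelated tetrahedral intermediate prevents over-addition, and the cold acidic inverse quench keeps the liberated hydroxylamine from adding to the new enone.

Step 12
Reactants: 17 (5R,6R)-5-ArP-6-ArB-7-[(tert-butyldimethylsilyl)oxy]hept-1-en-3-one
Product: 19 (5R,6R)-5-ArP-6-ArB-7-[(tert-butyldimethylsilyl)oxy]-4-diazohept-1-en-3-one, via trifluoroacetyl ketone 18 (not isolated)
Conditions: LiN(SiMe3)2, THF, −78 °C; CF3CO2CH2CF3; then MsN3, Et3N, H2O, MeCN, rt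
Reagents that add atoms: methanesulfonyl azide, CS(=O)(=O)N=[N+]=[N-]
Why: Detrifluoroacetylative diazo transfer: the vinyl side has no α-hydrogen, so kinetic enolisation and trifluoroacetylation occur only at the CH2 next to C4, and the activated 1,3-dicarbonyl 18 accepts the diazo group with loss of the trifluoroacetyl unit; C3 and C4 are not α to the carbonyl and are not at risk.

Step 13
Reactants: 19 (5R,6R)-5-ArP-6-ArB-7-[(tert-butyldimethylsilyl)oxy]-4-diazohept-1-en-3-one; 20 (triisopropylsilyloxy)ethyne
Product: 25 4-[(1S,2R)-1-ArP-2-ArB-3-[(tert-butyldimethylsilyl)oxy]propyl]-3-[(triisopropylsilyl)oxy]phenol, via vinylketene 21 (not isolated), via vinylcyclobutenone 22 (not isolated), via dienylketene 23 (not isolated), via cyclohexadienone 24 (not isolated)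
Conditions: 20 (3 equiv), hν (Hg lamp, Pyrex filter, > 300 nm), degassed ClCH2CH2Cl, rt; then 80 °C
Reagents that add atoms: none
Why: Irradiation expels N2 and triggers a Wolff rearrangement in which the vinyl group shifts from the carbonyl carbon to the diazo carbon (C4a–C5), giving vinylketene 21; this is the photochemical Danheiser benzannulation, whose closest known form is the union of α-diazo enones with siloxyalkynes to give resorcinol monosilyl ethers. Ketene 21 adds the electron-rich alkyne in a [2+2] cycloaddition in which the nucleophilic CH terminus of 20 bonds to the ketene carbonyl carbon (C7–C8) and the oxygen-bearing carbon to the ketene α-carbon (C4a–C8a), giving 4-vinylcyclobutenone 22. Warming opens 22 by reversible 4π-electrocyclic cleavage to dienylketene 23, and the isomer with vinyl cis to the ketene closes ring A by a thermal 6π-electrocyclisation (C6–C7) to cyclohexadienone 24, which tautomerises to phenol 25. Ring A thus closes by a six-electron electrocyclic process, the four-membered ring being only a relay. No stereocentre is created: the quaternary centre of 22 is erased on aromatisation, and C3 and C4 lie β and γ to the ketone and are not touched by neutral photolysis and thermolysis. The step needs the vinyl shift to outrun a 1,2-hydride shift and attack of a free carbene on an ortho-benzyloxy oxygen, which direct photolysis of the s-Z conformer (accessible because vinyl is small) favours. It also needs the polarity-matched regiochemistry of the [2+2] step, which places OTIPS ortho and OH para to the side chain. The excess of 20 is there to trap the unsubstituted vinylketene before it oligomerises or acylates the product phenol.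

Step 14
Reactants: 25 4-[(1S,2R)-1-ArP-2-ArB-3-[(tert-butyldimethylsilyl)oxy]propyl]-3-[(triisopropylsilyl)oxy]phenol
Product: 26 [5-(benzyloxy)-2-[(1S,2R)-1-ArP-2-ArB-3-[(tert-butyldimethylsilyl)oxy]propyl]phenoxy]triisopropylsilane
Conditions: BnBr, K2CO3, acetone, 50 °C
Reagents that add atoms: benzyl bromide, BrCc1ccccc1
Why: Williamson etherification of the only free phenol (C7–OH), which must be masked before the second ring-A oxygen is released; the hindered aryl TIPS ether survives carbonate in acetone.

Step 15
Reactants: 26 [5-(benzyloxy)-2-[(1S,2R)-1-ArP-2-ArB-3-[(tert-butyldimethylsilyl)oxy]propyl]phenoxy]triisopropylsilane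
Product: 27 5-(benzyloxy)-2-[(1S,2R)-1-ArP-2-ArB-3-hydroxypropyl]phenol
Conditions: Bu4NF, THF, 0 °C → rt; aq. NH4Cl
Reagents that add atoms: none
Why: Fluoride-induced cleavage of both silyl ethers gives the C8a phenol and the C2 alcohol in one operation; benzyl and allyl ethers are inert.

Step 16
Reactants: 27 5-(benzyloxy)-2-[(1S,2R)-1-ArP-2-ArB-3-hydroxypropyl]phenol
Product: 28 (3R,4S)-4-ArP-7-(benzyloxy)-3-ArB-chromane
Conditions: PPh3, DIAD, THF, 0 °C → rt
Reagents that add atoms: none
Why: Intramolecular Mitsunobu etherification: the activated primary alcohol is displaced by the neighbouring phenol in a 6-exo-tet closure (O1–C2); no stereocentre takes part, so the trans-(3R,4S) relationship set in step 7 is carried into the ring.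

Step 17
Reactants: 28 (3R,4S)-4-ArP-7-(benzyloxy)-3-ArB-chromane
Product: 29 3,5-bis(benzyloxy)-4-Chr-phenol
Conditions: Pd(PPh3)4 (cat.), morpholine, THF, rt
Reagents that add atoms: none
Why: Tsuji–Trost-type allyl transfer from the aryl allyl ether to morpholine through a π-allyl complex of palladium; the medium is neutral, which the acid-labile C4–aryl bond requires, and only the oxygen para to C4 is freed.

Step 18
Reactants: 29 3,5-bis(benzyloxy)-4-Chr-phenol
Product: 30 2,4-bis(benzyloxy)-3-Chr-6-hydroxybenzaldehyde
Conditions: MgCl2, Et3N, (CH2O)n, MeCN, reflux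
Reagents that add atoms: formaldehyde (as paraformaldehyde), C=O
Why: Magnesium-mediated ortho-formylation (Casnati–Skattebøl type): the magnesium phenoxide delivers formaldehyde to its ortho carbon and a second formaldehyde oxidises the benzylic alkoxide. Only the free-phenol ring reacts, its two ortho positions are equivalent, and no acid is used, so the future flavanone C4 is placed next to the oxygen that will be flavanone O1.

Step 19
Reactants: 30 2,4-bis(benzyloxy)-3-Chr-6-hydroxybenzaldehyde
Product: 31 1-[2,4-bis(benzyloxy)-3-Chr-6-hydroxyphenyl]prop-2-yn-1-ol (carbinol epimers)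
Conditions: HC≡CMgBr (3 equiv), THF, 0 °C → rt; aq. NH4Cl
Reagents that add atoms: ethynylmagnesium bromide, C#C[Mg]Br
Why: 1,2-Addition of an alkynyl Grignard reagent to the magnesium phenoxide of the salicylaldehyde; the new carbinol centre is destroyed in the next step, so its configuration is immaterial.

Step 20
Reactants: 31 1-[2,4-bis(benzyloxy)-3-Chr-6-hydroxyphenyl]prop-2-yn-1-ol
Product: 33 5,7-bis(benzyloxy)-6-Chr-4H-chromen-4-one, via ynone 32 (not isolated)
Conditions: MnO2, CH2Cl2, rt; then Et2NH, EtOH, 50 °C
Reagents that add atoms: none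
Why: MnO2 oxidises the benzylic propargylic alcohol to the 2-hydroxyaryl ynone; the secondary amine adds to it to give an enaminone that closes 6-endo with loss of the amine (the enaminone route to chromones), which avoids 5-exo closure to a benzofuranone.

Step 21
Reactants: 33 5,7-bis(benzyloxy)-6-Chr-4H-chromen-4-one; 34 4-(benzyloxy)phenylboronic acid
Product: 35 (2S)-5,7-bis(benzyloxy)-2-[4-(benzyloxy)phenyl]-6-Chr-chroman-4-one
Conditions: Pd(OCOCF3)2 (10 mol %), (R)-t-BuPyOx (12 mol %), NH4PF6, H2O, ClCH2CH2Cl, 60 °C
Reagents that add atoms: none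
Why: Asymmetric conjugate addition of an arylboronic acid to a chromone under cationic divalent palladium with a pyridine-oxazoline ligand. The aryl–palladium species adds across C2=C3 on the face chosen by the ligand alone, since the isoflavan stereocentres are five bonds away. The (R)-ligand is assigned by analogy with the known facial sense for cyclic enones and should give 2S; the base-free medium avoids retro-oxa-Michael opening of the product.

Step 22
Reactants: 35 (2S)-5,7-bis(benzyloxy)-2-[4-(benzyloxy)phenyl]-6-Chr-chroman-4-one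
Product: 36 (2S)-5,7-dihydroxy-6-[(3R,4S)-7-hydroxy-3-(3-hydroxy-2,4-dimethoxyphenyl)chroman-4-yl]-2-(4-hydroxyphenyl)chroman-4-one
Conditions: H2 (1 atm), 10% Pd/C, EtOAc–MeOH, rt
Reagents that add atoms: none
Why: Hydrogenolysis of five benzyl ethers under neutral conditions; no acid or base reaches the C4–aryl bond or the epimerisable flavanone C2, and the reaction is stopped once the benzyl groups are gone so that the aryl ketone and the benzylic C2–O1 bond are spared.

## Compound list

1 | 2,6-dimethoxyphenol | COc1cccc(OC)c1O | starting material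
2 | 2-(benzyloxy)-1,3-dimethoxybenzene | COc1cccc(OC)c1OCc1ccccc1 | intermediate
3 | 3-(benzyloxy)-2,4-dimethoxybenzaldehyde | COc1ccc(C=O)c(OC)c1OCc1ccccc1 | intermediate
4 | 2-(benzyloxy)-1,3-dimethoxy-4-(2-methoxyvinyl)benzene (E/Z) | COC=Cc1ccc(OC)c(OCc2ccccc2)c1OC | intermediate
5 | 2-[3-(benzyloxy)-2,4-dimethoxyphenyl]acetaldehyde | COc1ccc(CC=O)c(OC)c1OCc1ccccc1 | intermediate
6 | 3,5-bis(benzyloxy)phenol | Oc1cc(OCc2ccccc2)cc(OCc2ccccc2)c1 | starting material
7 | 2,6-bis(benzyloxy)-4-hydroxybenzaldehyde | O=Cc1c(OCc2ccccc2)cc(O)cc1OCc1ccccc1 | intermediate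
8 | 4-(allyloxy)-2,6-bis(benzyloxy)benzaldehyde | O=Cc1c(OCc2ccccc2)cc(OCC=C)cc1OCc1ccccc1 | intermediate
9 | dimethyl malonate | COC(=O)CC(=O)OC | starting material
10 | dimethyl 2-[4-(allyloxy)-2,6-bis(benzyloxy)benzylidene]malonate | COC(=O)C(=Cc1c(OCc2ccccc2)cc(OCC=C)cc1OCc1ccccc1)C(=O)OC | intermediate
11 | dimethyl 2-[(1S,2R)-1-ArP-2-ArB-3-oxopropyl]malonate | COc1ccc([C@H](C=O)[C@@H](C(C(=O)OC)C(=O)OC)c2c(OCc3ccccc3)cc(OCC=C)cc2OCc2ccccc2)c(OC)c1OCc1ccccc1 | intermediate
12 | dimethyl 2-[(1S,2R)-1-ArP-2-ArB-3-hydroxypropyl]malonate | COc1ccc([C@H](CO)[C@@H](C(C(=O)OC)C(=O)OC)c2c(OCc3ccccc3)cc(OCC=C)cc2OCc2ccccc2)c(OC)c1OCc1ccccc1 | intermediate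
13 | methyl (4S,5R)-4-ArP-5-ArB-2-oxotetrahydro-2H-pyran-3-carboxylate (C3 epimers) | COc1ccc([C@@H]2COC(=O)C(C(=O)OC)[C@H]2c2c(OCc3ccccc3)cc(OCC=C)cc2OCc2ccccc2)c(OC)c1OCc1ccccc1 | intermediate
14 | (4R,5R)-4-ArP-5-ArB-tetrahydro-2H-pyran-2-one | COc1ccc([C@@H]2COC(=O)C[C@H]2c2c(OCc3ccccc3)cc(OCC=C)cc2OCc2ccccc2)c(OC)c1OCc1ccccc1 | intermediate
15 | (3R,4R)-3-ArP-4-ArB-5-hydroxy-N-methoxy-N-methylpentanamide | COc1ccc([C@H](CO)[C@@H](CC(=O)N(C)OC)c2c(OCc3ccccc3)cc(OCC=C)cc2OCc2ccccc2)c(OC)c1OCc1ccccc1 | intermediate
16 | (3R,4R)-3-ArP-4-ArB-5-[(tert-butyldimethylsilyl)oxy]-N-methoxy-N-methylpentanamide | COc1ccc([C@H](CO[Si](C)(C)C(C)(C)C)[C@@H](CC(=O)N(C)OC)c2c(OCc3ccccc3)cc(OCC=C)cc2OCc2ccccc2)c(OC)c1OCc1ccccc1 | intermediate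
17 | (5R,6R)-5-ArP-6-ArB-7-[(tert-butyldimethylsilyl)oxy]hept-1-en-3-one | COc1ccc([C@H](CO[Si](C)(C)C(C)(C)C)[C@@H](CC(=O)C=C)c2c(OCc3ccccc3)cc(OCC=C)cc2OCc2ccccc2)c(OC)c1OCc1ccccc1 | intermediate
18 | (5S,6R)-5-ArP-6-ArB-7-[(tert-butyldimethylsilyl)oxy]-4-(trifluoroacetyl)hept-1-en-3-one (C4 epimers and enol forms) | COc1ccc([C@H](CO[Si](C)(C)C(C)(C)C)[C@@H](C(C(=O)C=C)C(=O)C(F)(F)F)c2c(OCc3ccccc3)cc(OCC=C)cc2OCc2ccccc2)c(OC)c1OCc1ccccc1 | intermediate
19 | (5R,6R)-5-ArP-6-ArB-7-[(tert-butyldimethylsilyl)oxy]-4-diazohept-1-en-3-one | COc1ccc([C@H](CO[Si](C)(C)C(C)(C)C)[C@@H](C(=[N+]=[N-])C(=O)C=C)c2c(OCc3ccccc3)cc(OCC=C)cc2OCc2ccccc2)c(OC)c1OCc1ccccc1 | intermediate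
20 | (triisopropylsilyloxy)ethyne | C#CO[Si](C(C)C)(C(C)C)C(C)C | starting material
21 | 2-[(1R,2R)-1-ArP-2-ArB-3-[(tert-butyldimethylsilyl)oxy]propyl]buta-1,3-dien-1-one | COc1ccc([C@H](CO[Si](C)(C)C(C)(C)C)[C@@H](C(C=C)=C=O)c2c(OCc3ccccc3)cc(OCC=C)cc2OCc2ccccc2)c(OC)c1OCc1ccccc1 | intermediate
22 | 4-[(1R,2R)-1-ArP-2-ArB-3-[(tert-butyldimethylsilyl)oxy]propyl]-3-[(triisopropylsilyl)oxy]-4-vinylcyclobut-2-en-1-one (ring C4 epimers) | COc1ccc([C@H](CO[Si](C)(C)C(C)(C)C)[C@@H](C2(C=C)C(=O)C=C2O[Si](C(C)C)(C(C)C)C(C)C)c2c(OCc3ccccc3)cc(OCC=C)cc2OCc2ccccc2)c(OC)c1OCc1ccccc1 | intermediate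
23 | (3Z)-4-[(1S,2R)-1-ArP-2-ArB-3-[(tert-butyldimethylsilyl)oxy]propyl]-3-[(triisopropylsilyl)oxy]hexa-1,3,5-trien-1-one | COc1ccc([C@H](CO[Si](C)(C)C(C)(C)C)[C@@H](C(/C=C)=C(O[Si](C(C)C)(C(C)C)C(C)C)/C=C=O)c2c(OCc3ccccc3)cc(OCC=C)cc2OCc2ccccc2)c(OC)c1OCc1ccccc1 | intermediate
24 | 4-[(1S,2R)-1-ArP-2-ArB-3-[(tert-butyldimethylsilyl)oxy]propyl]-3-[(triisopropylsilyl)oxy]cyclohexa-2,4-dien-1-one | COc1ccc([C@H](CO[Si](C)(C)C(C)(C)C)[C@@H](C2=CCC(=O)C=C2O[Si](C(C)C)(C(C)C)C(C)C)c2c(OCc3ccccc3)cc(OCC=C)cc2OCc2ccccc2)c(OC)c1OCc1ccccc1 | intermediate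
25 | 4-[(1S,2R)-1-ArP-2-ArB-3-[(tert-butyldimethylsilyl)oxy]propyl]-3-[(triisopropylsilyl)oxy]phenol | COc1ccc([C@H](CO[Si](C)(C)C(C)(C)C)[C@@H](c2ccc(O)cc2O[Si](C(C)C)(C(C)C)C(C)C)c2c(OCc3ccccc3)cc(OCC=C)cc2OCc2ccccc2)c(OC)c1OCc1ccccc1 | intermediate
26 | [5-(benzyloxy)-2-[(1S,2R)-1-ArP-2-ArB-3-[(tert-butyldimethylsilyl)oxy]propyl]phenoxy]triisopropylsilane | COc1ccc([C@H](CO[Si](C)(C)C(C)(C)C)[C@@H](c2ccc(OCc3ccccc3)cc2O[Si](C(C)C)(C(C)C)C(C)C)c2c(OCc3ccccc3)cc(OCC=C)cc2OCc2ccccc2)c(OC)c1OCc1ccccc1 | intermediate
27 | 5-(benzyloxy)-2-[(1S,2R)-1-ArP-2-ArB-3-hydroxypropyl]phenol | COc1ccc([C@H](CO)[C@@H](c2ccc(OCc3ccccc3)cc2O)c2c(OCc3ccccc3)cc(OCC=C)cc2OCc2ccccc2)c(OC)c1OCc1ccccc1 | intermediate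
28 | (3R,4S)-4-ArP-7-(benzyloxy)-3-ArB-chromane | COc1ccc([C@@H]2COc3cc(OCc4ccccc4)ccc3[C@H]2c2c(OCc3ccccc3)cc(OCC=C)cc2OCc2ccccc2)c(OC)c1OCc1ccccc1 | intermediate
29 | 3,5-bis(benzyloxy)-4-Chr-phenol | COc1ccc([C@@H]2COc3cc(OCc4ccccc4)ccc3[C@H]2c2c(OCc3ccccc3)cc(O)cc2OCc2ccccc2)c(OC)c1OCc1ccccc1 | intermediate
30 | 2,4-bis(benzyloxy)-3-Chr-6-hydroxybenzaldehyde | COc1ccc([C@@H]2COc3cc(OCc4ccccc4)ccc3[C@H]2c2c(OCc3ccccc3)c(C=O)c(O)cc2OCc2ccccc2)c(OC)c1OCc1ccccc1 | intermediate
31 | 1-[2,4-bis(benzyloxy)-3-Chr-6-hydroxyphenyl]prop-2-yn-1-ol (carbinol epimers) | COc1ccc([C@@H]2COc3cc(OCc4ccccc4)ccc3[C@H]2c2c(OCc3ccccc3)c(C(O)C#C)c(O)cc2OCc2ccccc2)c(OC)c1OCc1ccccc1 | intermediate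
32 | 1-[2,4-bis(benzyloxy)-3-Chr-6-hydroxyphenyl]prop-2-yn-1-one | COc1ccc([C@@H]2COc3cc(OCc4ccccc4)ccc3[C@H]2c2c(OCc3ccccc3)c(C(=O)C#C)c(O)cc2OCc2ccccc2)c(OC)c1OCc1ccccc1 | intermediate
33 | 5,7-bis(benzyloxy)-6-Chr-4H-chromen-4-one | COc1ccc([C@@H]2COc3cc(OCc4ccccc4)ccc3[C@H]2c2c(OCc3ccccc3)cc3c(c2OCc2ccccc2)C(=O)C=CO3)c(OC)c1OCc1ccccc1 | intermediate
34 | 4-(benzyloxy)phenylboronic acid | OB(O)c1ccc(OCc2ccccc2)cc1 | starting material
35 | (2S)-5,7-bis(benzyloxy)-2-[4-(benzyloxy)phenyl]-6-Chr-chroman-4-one | COc1ccc([C@@H]2COc3cc(OCc4ccccc4)ccc3[C@H]2c2c(OCc3ccccc3)cc3c(c2OCc2ccccc2)C(=O)C[C@@H](c2ccc(OCc4ccccc4)cc2)O3)c(OC)c1OCc1ccccc1 | intermediate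
36 | (2S)-5,7-dihydroxy-6-[(3R,4S)-7-hydroxy-3-(3-hydroxy-2,4-dimethoxyphenyl)chroman-4-yl]-2-(4-hydroxyphenyl)chroman-4-one | COc1ccc([C@@H]2COc3cc(O)ccc3[C@H]2c2c(O)cc3c(c2O)C(=O)C[C@@H](c2ccc(O)cc2)O3)c(OC)c1O | target

## Step count and least certain steps

Total: 22 steps. Longest linear sequence: 19 steps (from 6 through steps 4–6 and 7–22; the branch from 1 through steps 1–3 and 7–22 is equally long).

**Step 13 (key step).**
- What may go wrong: after loss of nitrogen the excited diazo ketone or a free carbene may undergo a 1,2-hydride shift from C4 or be captured by an ortho-benzyloxy oxygen instead of rearranging. The unsubstituted vinylketene may also oligomerise or acylate the product phenol faster than it meets the alkyne, because the ketene α-carbon carries a very bulky substituent.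
- Fallback: this leaves the route at lactone 14 and generates the same ketene without a carbene. Deprotonation of 14 with LiN(iPr)2, aldol addition to acetaldehyde and dehydration (MsCl, Et3N, then DBU) would give the α-ethylidene lactone F1. Saponification, silylation of the hydroxy acid salt (TBSCl, imidazole) and cleavage of the silyl ester with K2CO3 in methanol would give the butenoic acid F2. 1-Chloro-N,N,2-trimethylpropenylamine would convert it into the acid chloride F3. Triethylamine in toluene at 80 °C in the presence of 20 would then effect 1,4-dehydrochlorination to vinylketene 21, which follows the same cascade through 22–24 and returns to the route at 25.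

**Step 7.**
- What may go wrong: slow addition, because the acceptor carries a di-ortho-substituted, electron-rich aryl group and the α-aryl enamine is a weak nucleophile. Slow addition gives time for self-condensation of 5 and for erosion of the configuration at the α-aryl aldehyde carbon before reduction.
- Fallback: this replaces enamine catalysis by a preformed auxiliary-bound enolate. Pinnick oxidation of 5 would give the arylacetic acid F7. Acylation of (R)-4-benzyloxazolidin-2-one through the pivaloyl mixed anhydride would give the imide F8. Its sodium (Z)-enolate (NaN(SiMe3)2, THF, −78 °C) would add to 10 to give the Michael adduct F9, in which the auxiliary fixes the ArB carbon as R. The sense at the ArP carbon would have to be confirmed and, if needed, steered by the counter-ion. LiBH4 would remove the auxiliary, and the resulting 12 lactonises, so the sequence returns to the route at 13.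

**Step 12.**
- What may go wrong: anionic polymerisation of the unsubstituted vinyl ketone, or conjugate addition of its own enolate, during deprotonation; and sluggish trifluoroacetylation next to the crowded C4.
- Fallback: this starts from amide 16 and masks the enone terminus. (E)-2-(Trimethylsilyl)vinyllithium, made from (E)-(2-bromovinyl)trimethylsilane and t-BuLi, would give the β-silyl enone F4, which resists both side reactions. The same diazo transfer would give the diazo ketone F5. Irradiation with 20 and heating would give the 6-(trimethylsilyl)phenol F6, with silicon on ring A next to the free hydroxyl. Ipso-protodesilylation at this doubly oxygen-activated position (brief CF3CO2H in CH2Cl2 at low temperature) returns to the route at 25.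

**Step 21.**
- What may go wrong: low conversion, because the 5,7-dialkoxy chromone is a poor acceptor and the boronic acid protodeboronates in competition; and insufficient or opposite facial selectivity for this substrate.
- Fallback: this gives up catalyst control and uses the fact that the C2 epimers are diastereomers. A non-selective addition of 34 to 33 (Pd(OCOCF3)2, 2,2'-bipyridine) would give 35 together with its (2R)-epimer F10, to be separated by chromatography. F10 would be recycled by base-induced opening (NaOAc, EtOH) to the chalcone F11, whose reclosure regenerates the mixture; the sequence returns to the route at 35.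

**Step 20.**
- What may go wrong: 5-exo closure of the ynone to a benzofuranone, or amine addition that stops at the enaminone.
- Fallback: this starts from aldehyde 30 and avoids the ynone. MeMgBr would give the carbinol F12 and MnO2 the 2-hydroxyacetophenone F13. N,N-Dimethylformamide dimethyl acetal would give the enaminone F14, which closes with loss of dimethylamine on warming in toluene with a little acetic acid and returns to the route at 33.

## Further compounds

F1 | step 13 | (4R,5R)-4-ArP-5-ArB-3-ethylidenetetrahydro-2H-pyran-2-one (E/Z) | COc1ccc([C@@H]2COC(=O)C(=CC)[C@H]2c2c(OCc3ccccc3)cc(OCC=C)cc2OCc2ccccc2)c(OC)c1OCc1ccccc1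
F2 | step 13 | 2-[(1R,2R)-1-ArP-2-ArB-3-[(tert-butyldimethylsilyl)oxy]propyl]but-2-enoic acid (E/Z) | COc1ccc([C@H](CO[Si](C)(C)C(C)(C)C)[C@@H](C(=CC)C(=O)O)c2c(OCc3ccccc3)cc(OCC=C)cc2OCc2ccccc2)c(OC)c1OCc1ccccc1
F3 | step 13 | 2-[(1R,2R)-1-ArP-2-ArB-3-[(tert-butyldimethylsilyl)oxy]propyl]but-2-enoyl chloride (E/Z) | COc1ccc([C@H](CO[Si](C)(C)C(C)(C)C)[C@@H](C(=CC)C(=O)Cl)c2c(OCc3ccccc3)cc(OCC=C)cc2OCc2ccccc2)c(OC)c1OCc1ccccc1
F4 | step 12 | (1E,5R,6R)-5-ArP-6-ArB-7-[(tert-butyldimethylsilyl)oxy]-1-(trimethylsilyl)hept-1-en-3-one | COc1ccc([C@H](CO[Si](C)(C)C(C)(C)C)[C@@H](CC(=O)/C=C/[Si](C)(C)C)c2c(OCc3ccccc3)cc(OCC=C)cc2OCc2ccccc2)c(OC)c1OCc1ccccc1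
F5 | step 12 | (1E,5R,6R)-5-ArP-6-ArB-7-[(tert-butyldimethylsilyl)oxy]-4-diazo-1-(trimethylsilyl)hept-1-en-3-one | COc1ccc([C@H](CO[Si](C)(C)C(C)(C)C)[C@@H](C(=[N+]=[N-])C(=O)/C=C/[Si](C)(C)C)c2c(OCc3ccccc3)cc(OCC=C)cc2OCc2ccccc2)c(OC)c1OCc1ccccc1
F6 | step 12 | 4-[(1S,2R)-1-ArP-2-ArB-3-[(tert-butyldimethylsilyl)oxy]propyl]-3-[(triisopropylsilyl)oxy]-6-(trimethylsilyl)phenol | COc1ccc([C@H](CO[Si](C)(C)C(C)(C)C)[C@@H](c2cc([Si](C)(C)C)c(O)cc2O[Si](C(C)C)(C(C)C)C(C)C)c2c(OCc3ccccc3)cc(OCC=C)cc2OCc2ccccc2)c(OC)c1OCc1ccccc1
F7 | step 7 | 2-[3-(benzyloxy)-2,4-dimethoxyphenyl]acetic acid | COc1ccc(CC(=O)O)c(OC)c1OCc1ccccc1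
F8 | step 7 | (4R)-4-benzyl-3-[2-[3-(benzyloxy)-2,4-dimethoxyphenyl]acetyl]oxazolidin-2-one | COc1ccc(CC(=O)N2[C@H](Cc3ccccc3)COC2=O)c(OC)c1OCc1ccccc1
F9 | step 7 | dimethyl 2-[(1S,2R)-1-ArP-2-ArB-3-[(4R)-4-benzyl-2-oxooxazolidin-3-yl]-3-oxopropyl]malonate | COc1ccc([C@H](C(=O)N2[C@H](Cc3ccccc3)COC2=O)[C@@H](C(C(=O)OC)C(=O)OC)c2c(OCc3ccccc3)cc(OCC=C)cc2OCc2ccccc2)c(OC)c1OCc1ccccc1
F10 | step 21 | (2R)-5,7-bis(benzyloxy)-2-[4-(benzyloxy)phenyl]-6-Chr-chroman-4-one | COc1ccc([C@@H]2COc3cc(OCc4ccccc4)ccc3[C@H]2c2c(OCc3ccccc3)cc3c(c2OCc2ccccc2)C(=O)C[C@H](c2ccc(OCc4ccccc4)cc2)O3)c(OC)c1OCc1ccccc1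
F11 | step 21 | (E)-1-[2,4-bis(benzyloxy)-3-Chr-6-hydroxyphenyl]-3-[4-(benzyloxy)phenyl]prop-2-en-1-one | COc1ccc([C@@H]2COc3cc(OCc4ccccc4)ccc3[C@H]2c2c(OCc3ccccc3)cc(O)c(c2OCc2ccccc2)C(=O)/C=C/c2ccc(OCc3ccccc3)cc2)c(OC)c1OCc1ccccc1
F12 | step 20 | 1-[2,4-bis(benzyloxy)-3-Chr-6-hydroxyphenyl]ethanol (carbinol epimers) | COc1ccc([C@@H]2COc3cc(OCc4ccccc4)ccc3[C@H]2c2c(OCc3ccccc3)c(C(C)O)c(O)cc2OCc2ccccc2)c(OC)c1OCc1ccccc1
F13 | step 20 | 1-[2,4-bis(benzyloxy)-3-Chr-6-hydroxyphenyl]ethanone | COc1ccc([C@@H]2COc3cc(OCc4ccccc4)ccc3[C@H]2c2c(OCc3ccccc3)c(C(C)=O)c(O)cc2OCc2ccccc2)c(OC)c1OCc1ccccc1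
F14 | step 20 | (E)-1-[2,4-bis(benzyloxy)-3-Chr-6-hydroxyphenyl]-3-(dimethylamino)prop-2-en-1-one | COc1ccc([C@@H]2COc3cc(OCc4ccccc4)ccc3[C@H]2c2c(OCc3ccccc3)c(C(=O)/C=C/N(C)C)c(O)cc2OCc2ccccc2)c(OC)c1OCc1ccccc1
A1 | alternative 1 | methyl 2-[(3R,4R)-7-(benzyloxy)-3-ArB-chroman-4-yl]-3-oxo-4-[(2S)-2-[4-(benzyloxy)phenyl]-4-oxo-3,4-dihydro-2H-pyran-6-yl]butanoate (C2 of the butanoate unassigned) | COc1ccc([C@@H]2COc3cc(OCc4ccccc4)ccc3[C@H]2C(C(=O)OC)C(=O)CC2=CC(=O)C[C@@H](c3ccc(OCc4ccccc4)cc3)O2)c(OC)c1OCc1ccccc1
A2 | alternative 1 | (2S)-2-[4-(benzyloxy)phenyl]-6-Chr-5,7-dihydroxychroman-4-one | COc1ccc([C@@H]2COc3cc(OCc4ccccc4)ccc3[C@H]2c2c(O)cc3c(c2O)C(=O)C[C@@H](c2ccc(OCc4ccccc4)cc2)O3)c(OC)c1OCc1ccccc1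
A3 | alternative 2 | tert-butyl 2-[2,4-bis(benzyloxy)-3-Chr-6-hydroxybenzoyl]-3-[4-(benzyloxy)phenyl]acrylate (alkene geometry unassigned) | COc1ccc([C@@H]2COc3cc(OCc4ccccc4)ccc3[C@H]2c2c(OCc3ccccc3)cc(O)c(C(=O)C(C(=O)OC(C)(C)C)=Cc3ccc(OCc4ccccc4)cc3)c2OCc2ccccc2)c(OC)c1OCc1ccccc1
A4 | alternative 2 | tert-butyl (2S)-5,7-bis(benzyloxy)-2-[4-(benzyloxy)phenyl]-6-Chr-4-oxochroman-3-carboxylate (C3 unassigned) | COc1ccc([C@@H]2COc3cc(OCc4ccccc4)ccc3[C@H]2c2c(OCc3ccccc3)cc3c(c2OCc2ccccc2)C(=O)C(C(=O)OC(C)(C)C)[C@@H](c2ccc(OCc4ccccc4)cc2)O3)c(OC)c1OCc1ccccc1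
A5 | alternative 3 | (3S)-3-(4-acetoxyphenyl)-3-[3,5-bis(benzyloxy)-4-Chr-phenoxy]propanoic acid | COc1ccc([C@@H]2COc3cc(OCc4ccccc4)ccc3[C@H]2c2c(OCc3ccccc3)cc(O[C@@H](CC(=O)O)c3ccc(OC(C)=O)cc3)cc2OCc2ccccc2)c(OC)c1OCc1ccccc1
A6 | alternative 3 | 4-[(2S)-5,7-bis(benzyloxy)-6-Chr-4-oxochroman-2-yl]phenyl acetate | COc1ccc([C@@H]2COc3cc(OCc4ccccc4)ccc3[C@H]2c2c(OCc3ccccc3)cc3c(c2OCc2ccccc2)C(=O)C[C@@H](c2ccc(OC(C)=O)cc2)O3)c(OC)c1OCc1ccccc1
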